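Book the loss of D in the dusk flask as a fixed amount per day, and test that booking once the reckoning stands.

in all of them: G 0.020 M

| charge | X | L | remark | time |
|---|---|---|---|---|
| dusk | 0.060 M (fed, over 6.0 h) | 0.40 mM | the very flask that is asked about, followed so far |  |
| summer | 0.12 M (fed, over 6.0 h) | 0.40 mM | run made earlier |  |
| flask | 0.0600 M (fed, over 6.0 h) | 0.400 mM |  | 5.0 d |

dusk run (percent of the G charged)

| time / h | D / % | G / % |
|---|---|---|
| 12.0 | 5.6 | 1.2 |
| 20.0 | 8.1 | 0 |
| 30.0 | 11.0 | 0.3 |
| 50.0 | 14.3 | 0.2 |

summer run (percent of the G charged)

| time / d | D / % | G / % |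
|---|---|---|
| 0.500 | 12.5 | 1.5 |
| 1.04 | 27.1 | 0.2 |
| 2.50 | 35.9 | 0 |
| 5.00 | 15.5 | 0 |

(each reading ± 1 percentage point)

- the earlier runs were read with a standard deviation of 1 percentage point
- a reading or a percentage of D counts all its forms, free or not

* time, not beyond 5.0 d, at which the flask holds most D
* the amount of D, in percent of the G charged, at that time

Read the net gains of D as fractions of the G charged per day: 0.270 d⁻¹ in summer between 0.500 d and 1.04 d, 0.0720 d⁻¹ in dusk between 12.0 h and 30.0 h, then 0.0396 d⁻¹ in dusk up to 50.0 h.

G reads 1.5% or less from those times on, with D at 12.5% in summer at 0.500 d, so take D as formed from an intermediate. Take that step as pseudo-first-order, with X in excess and the gross formation of D proportional to X; with X taken at its charge and the same amount of intermediate in both runs, summer forms 2.00 times what dusk forms.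

Add the same loss to both net gains and solve. This gives the standing loss, the fraction of the G charged that D loses per day, assumed equal in dusk and summer over these readings and independent of the amount of D there: 0.126 d⁻¹, a reading with the scatter of its points.

Gross formation in dusk is then 0.198 d⁻¹, falling to 0.166 d⁻¹ at a decay constant of 0.225 d⁻¹. D peaks where formation meets the standing loss, so commit to 2.88 d and 15.3%.

Now reforge the weak link. Try a loss proportional to D instead, with mean D 8.30% in dusk and 19.8% in summer: the rate constant comes out at −3.95 d⁻¹, which is negative, though on noisy points. So keep the fixed loss, zero order in total D, and read it, as a guess, as one dissolved concentration of D held steady beneath a solid.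

The forecast says 4 d and 20%, “a broad maximum around 4 days”; this reckoning stands earlier, and lower.

The flask gives 1.98 d and 13.2%. Of that D, 9.33% then stands as crystals, E.

    G → Q (k = 1.71 × 10⁻⁴ s⁻¹)
    X + Q → D (k = 6.19 × 10⁻⁵ L mol⁻¹ s⁻¹)
    E ⇌ D, rate k3*(cs3 - [D]) while solid is left; crystals form when [D] > cs3 (solubility = 0.780 mM, k = 0.0116 s⁻¹)
    G + L → Z (k = 0.0722 L mol⁻¹ s⁻¹)
    D → J (k = 4.68 × 10⁻⁵ s⁻¹)

Put the standing loss on a neighbouring flask with 0.036 M of X: by this reckoning gross formation scales to 0.119 d⁻¹, less than the standing loss of 0.126 d⁻¹, and that flask's D tops out at 3.80%.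

The numbers in the tables were generated by integration for substances that don't exist; the scatter is artificial.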